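(The readings stem from a simulated flask with made-up constants; scatter was added.)

| flask | acidic substrate | free base | electrophile | protic impurity | remark | time |
|---|---|---|---|---|---|---|
| gamma | 0.10 M | 0.95 equiv | 2 equiv | 0.026 M | run made earlier |  |
| beta | 0.10 M | 0.95 equiv | 2 equiv | 0.039 M | run made earlier |  |
| alpha | 0.10 M | 0.95 equiv | 1.1 equiv | 0.030 M | run made earlier |  |
| Monday's | 0.10 M | 0.950 equiv | 2.00 equiv | 0.0300 M |  | 10 min |
| Friday's | 0.10 M | 0.950 equiv | 1.00 equiv | 0.0200 M |  | 10 min |

| gamma: time / min | gamma: product / % | beta: time / min | beta: product / % | alpha: time / min | alpha: product / % |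
|---|---|---|---|---|---|
| 0.833 | 74.1 | 2.00 | 88.3 | 0.833 | 51.8 |
| 2.50 | 91.0 | 4.00 | 91.3 | 2.50 | 75.5 |
| 5.00 | 92.0 | 6.00 | 90.9 | 5.00 | 84.3 |
| 8.00 | 93.1 | 8.00 | 91.8 | 8.00 | 87.3 |
| 10.0 | 92.4 | 10.0 | 92.3 | 10.0 | 87.6 |

(readings scatter by 0.5 percentage points)



- the winner by amount of product, in percent of the acidic substrate charged; "neither" if no more than 2 percentage points parts them (Monday's / Friday's / neither)
- how much product is there at the end, in percent of the acidic substrate charged: Monday's
- how much product is there at the end, in percent of the acidic substrate charged: Friday's

In the first instants of the gamma run, product climbs to 74.1% by 0.833 min. The alpha run, with 1.1 equiv of electrophile against 2 equiv and 0.030 M of protic impurity against 0.026 M, stands lower at 51.8%. In the middle, the gamma run reaches 91.0% by 2.50 min, and from 5.00 min on its readings scatter around a plateau of 92.5%. In the gamma run the free base, at 0.95 equiv the limiting reagent, sets a ceiling above that plateau, and the readings of the beta run, richer in protic impurity, level lower at a mean of 91.6%.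

At the end, then, the useful reading is 9.20%, the toll φ: the product missing below the base ceiling, in molar terms, per unit of protic impurity charged. That figure is the mean of 9.62% from gamma and 8.78% from beta, and it carries the scatter of their readings. Monday's, with 2.00 equiv of electrophile like those two runs, should therefore reach 92.2%. The last two alpha readings give a heavier toll of 25.2%, which puts a ceiling of 90.0% over Friday's. With 1.00 equiv of electrophile, less than alpha had, Friday's should still stand below that ceiling at 10 min, so Monday's leads by at least 2.2 percentage points.

The forecast gives Monday's, with 92.3% against 86.5%, and says of Friday's: “Electrophile runs short”.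

The flask gives Monday's, with 92.3% against 86.9%.

    electrophile + anion → product (k = 0.230 M⁻¹ s⁻¹)
    protic impurity + free base → quenched reagent (k = 0.290 M⁻¹ s⁻¹)
    acidic substrate + free base ⇌ protonated base + anion, settled at all times (K = 73.0)

In Monday's at 0.310 min, the anion's half-life by the step to product is 0.33 min, while the free base's half-life by the impurity step is 1.4 min. Monday's ends with 0.00270 M of quenched reagent, which is 8.99% of the impurity charged, against a toll φ of 9.20%. The neighbour of Monday's at 0.025 M of acidic substrate carries 1.20 equiv of protic impurity, so φ puts it at 84.0%. The computed flask gives 86.2%, with 6.48% of its impurity spent.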